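**Retrosynthetic overview**
- Feature: in each ring A the C2'–OH lies ortho to the C1 (or C4) ketone. The carbonyl oxygen can therefore hold palladium over the C2'–H bond, and both C2'–O bonds are made late by a twofold ketone-directed C–H oxygenation of the meso 1,4-diketone.
- For that step the four 4-oxygens are acetates, not methyl ethers. Rings B become inert to the oxidant and to undirected palladation, the ketones become less basic (less enolisation, less Paal–Knorr furan), and the last unmasking needs only cold carbonate.
- C2–C3 and both stereocentres come from oxidative homocoupling of the lithium enolate of 1,3-bis(4-methoxyphenyl)propan-1-one. The meso isomer is taken by crystallisation, then methyl is exchanged for acetyl.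
- The dihydrochalcone comes from 4'-methoxyacetophenone and 4-methoxybenzaldehyde by Claisen–Schmidt condensation and hydrogenation.
- Ring order: no ring is formed. All four benzene rings are bought.

Key step: step 6

Assumption: the (2R,3S) descriptors on a constitutionally symmetric chain define the achiral meso diastereomer, so relative configuration is the only stereochemical task.

Step 1
Reactants: 1 4'-methoxyacetophenone; 2 4-methoxybenzaldehyde
Product: 3 (E)-1,3-bis(4-methoxyphenyl)prop-2-en-1-one
Conditions: NaOH (aq), EtOH, 0 °C → rt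
Reagents that add atoms: none
Why: Claisen–Schmidt condensation, in which 2 has no α-hydrogen so only the enolate of 1 adds, and E1cB loss of water gives the conjugated (E)-enone, which should crystallise from the medium.

Step 2
Reactants: 3 (E)-1,3-bis(4-methoxyphenyl)prop-2-en-1-one
Product: 4 1,3-bis(4-methoxyphenyl)propan-1-one
Conditions: H2 (1 atm), 10% Pd/C, EtOAc, rt, stopped after one equivalent of H2
Reagents that add atoms: none
Why: Heterogeneous catalytic hydrogenation saturates the conjugated C=C far faster than it touches the electron-rich 4-methoxybenzoyl carbonyl, and no stereocentre arises.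

Step 3
Reactants: 4 1,3-bis(4-methoxyphenyl)propan-1-one (two molecules)
Product: 6 meso-(2R,3S)-2,3-bis(4-methoxybenzyl)-1,4-bis(4-methoxyphenyl)butane-1,4-dione, via lithium enolate 5 (not isolated)
Conditions: LiN(i-Pr)2 (1.05 equiv), THF, −78 °C; CuCl2 (1.1 equiv), DMF, −78 °C → rt; crystallisation from EtOAc/EtOH
Reagents that add atoms: none
Why: Copper-mediated oxidative homocoupling of a ketone enolate, in which CuCl2 takes one electron from 5 and two α-keto radical (or copper enolate) units join at C2–C3; both stereocentres are set here with little kinetic bias, so both diastereomers are expected, and the centrosymmetric, normally less soluble meso form is taken by fractional crystallisation and told from the racemate on a chiral HPLC phase, where only the racemate splits.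

Step 4
Reactants: 6 meso-(2R,3S)-2,3-bis(4-methoxybenzyl)-1,4-bis(4-methoxyphenyl)butane-1,4-dione
Product: 7 meso-(2R,3S)-2,3-bis(4-hydroxybenzyl)-1,4-bis(4-hydroxyphenyl)butane-1,4-dione
Conditions: BBr3 (8 equiv), CH2Cl2, −78 °C → rt; ice/H2O
Reagents that add atoms: none
Why: Lewis-acid cleavage of aryl methyl ethers (coordination at oxygen, then bromide attack on methyl) runs at or below room temperature while both carbonyl oxygens are held as boron adducts and cannot serve as enol nucleophiles, so C2 and C3 should be kept and 7 can be recrystallised.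

Step 5
Reactants: 7 meso-(2R,3S)-2,3-bis(4-hydroxybenzyl)-1,4-bis(4-hydroxyphenyl)butane-1,4-dione
Product: 8 meso-(2R,3S)-2,3-bis(4-acetoxybenzyl)-1,4-bis(4-acetoxyphenyl)butane-1,4-dione
Conditions: Ac2O (6 equiv), pyridine, 0 °C → rt; recrystallisation
Reagents that add atoms: acetic anhydride, CC(=O)OC(C)=O
Why: Pyridine-mediated O-acylation of phenols is too weakly basic to enolise the hindered ketones, and it turns four donor-substituted rings into electron-poor aryl esters that fit the oxidising medium of step 6.

Step 6
Reactants: 8 meso-(2R,3S)-2,3-bis(4-acetoxybenzyl)-1,4-bis(4-acetoxyphenyl)butane-1,4-dione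
Product: 10 meso-(2R,3S)-2,3-bis(4-acetoxybenzyl)-1,4-bis(4-acetoxy-2-hydroxyphenyl)butane-1,4-dione, via bis(aryl trifluoroacetate) 9 (not isolated)
Conditions: Pd(OCOCF3)2 (10 mol % per ketone), PhI(OCOCF3)2 (3–4 equiv), ClCH2CH2Cl, 70 °C; then H2O–THF, rt
Reagents that add atoms: [bis(trifluoroacetoxy)iodo]benzene, O=C(OI(OC(=O)C(F)(F)F)c1ccccc1)C(F)(F)F
Why: Each ketone oxygen binds the electrophilic divalent palladium trifluoroacetate, trifluoroacetate-assisted concerted metalation–deprotonation at C2'–H gives a five-membered palladacycle, PhI(OCOCF3)2 oxidises it to a tetravalent aryl palladium trifluoroacetate, and C–O reductive elimination delivers 9, whose two very labile trifluoroacetates are hydrolysed by water on work-up while the four acetates stay. The closest known reaction type is the ketone-directed palladium-catalysed ortho C–H hydroxylation of alkyl aryl ketones, α-branched ones included, with hypervalent iodine or persulfate oxidants; here it is only run twice in one molecule. No ring is closed (the palladacycles are transient) and no stereocentre is created, so C2 and C3 merely have to survive. Site selectivity: C2' and C6' of each para-substituted ring A are equivalent, a ring B C–H bond could be reached from a ketone only through a seven-membered palladacycle, the acetate carbonyls are much poorer donors than the ketones, and the acetoxy groups make rings B too electron-poor for undirected palladation or one-electron oxidation by the iodane, which 4-methoxybenzyl rings would not be. A further oxygenation at C6' is held back because the trifluoroacetoxy group deactivates ring A and twists the carbonyl out of the ring plane. Chemoselectivity against the enol: neat CF3CO2H/(CF3CO)2O would invite Paal–Knorr cyclodehydration of the 1,4-diketone to the furan and epimerisation through the same enol, so the reaction is run in ClCH2CH2Cl, where the only acid is the CF3CO2H released by turnover, and it is helped by the low basicity of the 4-acetoxybenzoyl carbonyls, the hindered tertiary α-C–H bonds and the need of the meso isomer to bring its two benzyl groups cis on ring closure.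

Step 7
Reactants: 10 meso-(2R,3S)-2,3-bis(4-acetoxybenzyl)-1,4-bis(4-acetoxy-2-hydroxyphenyl)butane-1,4-dione
Product: 11 meso-(2R,3S)-1,4-bis(2,4-dihydroxyphenyl)-2,3-bis(4-hydroxybenzyl)butane-1,4-dione (CNP0406969.1)
Conditions: K2CO3, degassed MeOH, argon, 0 °C → rt; 1 M HCl to pH 4
Reagents that add atoms: none
Why: Base-catalysed transesterification of aryl acetates is fast in the cold, and its first event is deprotonation of the 2'-OH groups, which turns each ketone into a vinylogous carboxylate whose tertiary α-hydrogen is out of reach of carbonate or methoxide, so the meso configuration should be kept.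

**Compound list**
1 | 4'-methoxyacetophenone | CC(=O)c1ccc(OC)cc1 | starting material
2 | 4-methoxybenzaldehyde | COc1ccc(C=O)cc1 | starting material
3 | (E)-1,3-bis(4-methoxyphenyl)prop-2-en-1-one | COc1ccc(/C=C/C(=O)c2ccc(OC)cc2)cc1 | intermediate
4 | 1,3-bis(4-methoxyphenyl)propan-1-one | COc1ccc(CCC(=O)c2ccc(OC)cc2)cc1 | intermediate
5 | lithium (Z)-enolate of 4 (not isolated) | [Li]O/C(c1ccc(OC)cc1)=C\Cc1ccc(OC)cc1 | intermediate
6 | meso-(2R,3S)-2,3-bis(4-methoxybenzyl)-1,4-bis(4-methoxyphenyl)butane-1,4-dione | O=C(c1ccc(OC)cc1)[C@@H](Cc1ccc(OC)cc1)[C@@H](Cc1ccc(OC)cc1)C(=O)c1ccc(OC)cc1 | intermediate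
7 | meso-(2R,3S)-2,3-bis(4-hydroxybenzyl)-1,4-bis(4-hydroxyphenyl)butane-1,4-dione | O=C(c1ccc(O)cc1)[C@@H](Cc1ccc(O)cc1)[C@@H](Cc1ccc(O)cc1)C(=O)c1ccc(O)cc1 | intermediate
8 | meso-(2R,3S)-2,3-bis(4-acetoxybenzyl)-1,4-bis(4-acetoxyphenyl)butane-1,4-dione | O=C(c1ccc(OC(C)=O)cc1)[C@@H](Cc1ccc(OC(C)=O)cc1)[C@@H](Cc1ccc(OC(C)=O)cc1)C(=O)c1ccc(OC(C)=O)cc1 | intermediate
9 | meso-(2R,3S)-2,3-bis(4-acetoxybenzyl)-1,4-bis[4-acetoxy-2-(trifluoroacetoxy)phenyl]butane-1,4-dione (not isolated) | O=C(c1ccc(OC(C)=O)cc1OC(=O)C(F)(F)F)[C@@H](Cc1ccc(OC(C)=O)cc1)[C@@H](Cc1ccc(OC(C)=O)cc1)C(=O)c1ccc(OC(C)=O)cc1OC(=O)C(F)(F)F | intermediate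
10 | meso-(2R,3S)-2,3-bis(4-acetoxybenzyl)-1,4-bis(4-acetoxy-2-hydroxyphenyl)butane-1,4-dione | O=C(c1ccc(OC(C)=O)cc1O)[C@@H](Cc1ccc(OC(C)=O)cc1)[C@@H](Cc1ccc(OC(C)=O)cc1)C(=O)c1ccc(OC(C)=O)cc1O | intermediate
11 | meso-(2R,3S)-1,4-bis(2,4-dihydroxyphenyl)-2,3-bis(4-hydroxybenzyl)butane-1,4-dione | O=C(c1ccc(O)cc1O)[C@@H](Cc1ccc(O)cc1)[C@@H](Cc1ccc(O)cc1)C(=O)c1ccc(O)cc1O | target

Total step count: 7. Longest linear sequence: 7 steps (1 or 2 to 11).

**Steps most likely to fail**

1. Step 6.
- What may go wrong: the CF3CO2H released by turnover may enolise the diketone. The enol is then drained into furan cyclodehydration, or the meso relationship is lost. The catalyst may also die after the first oxygenation, so that half-oxidised material piles up.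
- Fallback (the 2'-oxygens are bought instead of made): it sets out from 2. Claisen–Schmidt condensation of 2 with commercial 2',4'-dimethoxyacetophenone F1 (NaOH, EtOH) should give (E)-1-(2,4-dimethoxyphenyl)-3-(4-methoxyphenyl)prop-2-en-1-one F2. Hydrogenation (H2, Pd/C, EtOAc) should give 1-(2,4-dimethoxyphenyl)-3-(4-methoxyphenyl)propan-1-one F3. LiN(i-Pr)2 converts this into its lithium (Z)-enolate F4, which CuCl2 couples. Crystallisation should give meso-(2R,3S)-1,4-bis(2,4-dimethoxyphenyl)-2,3-bis(4-methoxybenzyl)butane-1,4-dione F5. BBr3 in CH2Cl2 (−78 °C → rt) cleaves all six methyl ethers, and the fallback comes back to the route at 11.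

2. Step 3.
- What may go wrong: poor simple diastereoselection may put most of the material into the racemic series, or the two diastereomers may co-crystallise.
- Fallback (thermodynamic in place of kinetic stereocontrol): it sets out from 4, which is coupled as in step 3 but without direct separation. The racemic diastereomer rac-(2R*,3R*)-2,3-bis(4-methoxybenzyl)-1,4-bis(4-methoxyphenyl)butane-1,4-dione F6 in the crude product is equilibrated with the meso form through the enolate by catalytic NaOEt in hot EtOH. On slow cooling the less soluble meso isomer should crystallise and pull the equilibrium. Mother liquors are recycled. The fallback comes back to the route at 6.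

3. Step 4.
- What may go wrong: Lewis-acid-triggered enolisation of the boron-complexed diketone may lead to cyclodehydration or to epimerisation at C2/C3. Cleavage of the two ethers para to the carbonyl groups may be sluggish and call for heating.
- Fallback (the protecting group is changed before the diketone exists, and unmasking is neutral): it sets out from 4. BBr3 acts on 4, which has neither a 1,4-dicarbonyl unit nor a stereocentre, to give 1,3-bis(4-hydroxyphenyl)propan-1-one F7. BnBr and K2CO3 in DMF give 1,3-bis(4-benzyloxyphenyl)propan-1-one F8. LiN(i-Pr)2 forms its lithium (Z)-enolate F9, and CuCl2 coupling with crystallisation should give meso-(2R,3S)-2,3-bis(4-benzyloxybenzyl)-1,4-bis(4-benzyloxyphenyl)butane-1,4-dione F10. Hydrogenolysis (H2, Pd/C, THF–EtOAc) frees the four phenols without acid or base, and the fallback comes back to the route at 7.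

**Further compounds**
F1 | step 6 | 2',4'-dimethoxyacetophenone | CC(=O)c1ccc(OC)cc1OC
F2 | step 6 | (E)-1-(2,4-dimethoxyphenyl)-3-(4-methoxyphenyl)prop-2-en-1-one | COc1ccc(/C=C/C(=O)c2ccc(OC)cc2OC)cc1
F3 | step 6 | 1-(2,4-dimethoxyphenyl)-3-(4-methoxyphenyl)propan-1-one | COc1ccc(CCC(=O)c2ccc(OC)cc2OC)cc1
F4 | step 6 | lithium (Z)-enolate of F3 | [Li]O/C(c1ccc(OC)cc1OC)=C\Cc1ccc(OC)cc1
F5 | step 6 | meso-(2R,3S)-1,4-bis(2,4-dimethoxyphenyl)-2,3-bis(4-methoxybenzyl)butane-1,4-dione | O=C(c1ccc(OC)cc1OC)[C@@H](Cc1ccc(OC)cc1)[C@@H](Cc1ccc(OC)cc1)C(=O)c1ccc(OC)cc1OC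
F6 | step 3 | rac-(2R*,3R*)-2,3-bis(4-methoxybenzyl)-1,4-bis(4-methoxyphenyl)butane-1,4-dione, drawn as the (2S,3S) enantiomer | O=C(c1ccc(OC)cc1)[C@@H](Cc1ccc(OC)cc1)[C@H](Cc1ccc(OC)cc1)C(=O)c1ccc(OC)cc1
F7 | step 4 | 1,3-bis(4-hydroxyphenyl)propan-1-one | O=C(CCc1ccc(O)cc1)c1ccc(O)cc1
F8 | step 4 | 1,3-bis(4-benzyloxyphenyl)propan-1-one | O=C(CCc1ccc(OCc2ccccc2)cc1)c1ccc(OCc2ccccc2)cc1
F9 | step 4 | lithium (Z)-enolate of F8 | [Li]O/C(c1ccc(OCc2ccccc2)cc1)=C\Cc1ccc(OCc2ccccc2)cc1
F10 | step 4 | meso-(2R,3S)-2,3-bis(4-benzyloxybenzyl)-1,4-bis(4-benzyloxyphenyl)butane-1,4-dione | O=C(c1ccc(OCc2ccccc2)cc1)[C@@H](Cc1ccc(OCc2ccccc2)cc1)[C@@H](Cc1ccc(OCc2ccccc2)cc1)C(=O)c1ccc(OCc2ccccc2)cc1
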